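22.9 h is the number to carry: the crossover time, the time at which over-reaction product equals target if their ratio grows in step with time. Here it comes from the last grey reading, as time times target over over-reaction product.

| setting | grey | blue | winter | dawn |
|---|---|---|---|---|
| substrate | 0.050 M | 0.050 M | 0.050 M | 0.050 M |
| partner | 0.22 M | 1.2 M | 0.200 M | 0.800 M |
| initiator | 0.50 mM | 0.50 mM | 0.50 mM | 0.50 mM |
| temperature | 45 °C | 56 °C | 50 °C | 50 °C |
| remark | run made earlier | run made earlier |  |  |
| time |  |  | 20 h | 20 h |

| run | time / h | target / % | over-reaction product / % | substrate / % |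
|---|---|---|---|---|
| grey | 1.50 | 1 | 3 | 80 |
| grey | 3.00 | 4 | 2 | 65 |
| grey | 6.00 | 6 | 4 | 43 |
| grey | 10.0 | 7 | 0 | 33 |
| grey | 20.0 | 8 | 7 | 24 |
| blue | 4.00 | 9 | 0 | 38 |
| blue | 8.00 | 15 | 4 | 38 |
| blue | 12.0 | 18 | 7 | 36 |
| blue | 15.0 | 23 | 5 | 34 |
| blue | 20.0 | 29 | 9 | 29 |

(scatter of a reading: 1.5 percentage points)

* the winner by share of target in all that became target or over-reaction product; "neither" if no more than 2 percentage points parts them (winter / dawn / neither)
* share of target in all that became target or over-reaction product, winter
* share of target in all that became target or over-reaction product, dawn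

- what was read earlier has a scatter of 1.5 percentage points, one standard deviation
- a reading or a percentage of target counts all its forms, free or not

1. Solve both ends. You assume that target forms steadily and over-reaction product forms from target. At short times the ratio of over-reaction product to target is then time over crossover time, and the share (the selectivity) stays high. At long times, on the same assumption, it keeps falling. Joined: share = crossover time / (crossover time + time).

2. Way one: winter has nearly grey's c(partner), 0.200 M against 0.22 M, so you use the grey value and set aside that winter runs at 50 °C, not 45 °C. That puts winter's share at 53.3%, as your estimate.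

3. Way two uses the earlier grey readings: summed time times target over summed over-reaction product gives 13.3 h, so a share of 39.9%. The ways part, and the likely cheat is the reading of 3% at 1.50 h, beside target 1% and a scatter of 1.5 percentage points. Without it, way two gives 19.7 h, a share of 49.6%, near way one.

4. For dawn, the last blue reading gives 64.4 h. Blue is richer in partner and hotter than dawn, and you let these cancel, so you put dawn's share at 76.3%. Your reckoning puts dawn ahead.

5. The forecast says dawn, with 62% for winter and 75% for dawn, and warns: “Partner and temperature are confounded between these runs.” Its winter stands higher than yours.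

6. The flask gives dawn as winner, with 54.0% for winter and 79.4% for dawn. The forecast's winter stands 8 points above the flask.

    initiator → 2 initiating radical (k = 1.61 × 10⁻⁵ min⁻¹, Ea = 112 kJ mol⁻¹)
    partner + first chain carrier → target + second chain carrier (k = 12400 M⁻¹ s⁻¹, Ea = 25.0 kJ mol⁻¹)
    2 first chain carrier → ended chains A (k = 2.70 × 10⁷ M⁻¹ s⁻¹, Ea = 22.0 kJ mol⁻¹)
    target → over-reaction product (k = 0.00232 min⁻¹, Ea = 98.0 kJ mol⁻¹)
    substrate + second chain carrier → by-product + first chain carrier (k = 12700 M⁻¹ s⁻¹, Ea = 32.0 kJ mol⁻¹)
    substrate ⇌ dormant form (K = 1.85, k = 0.00486 min⁻¹, Ea = 114 kJ mol⁻¹, ΔH = −63.0 kJ mol⁻¹)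
    partner + target ⇌ idle adduct, settled at all times (K = 7.45 M⁻¹, ΔH = 8.00 kJ mol⁻¹)
    2 second chain carrier → ended chains B (k = 4.00 × 10⁸ M⁻¹ s⁻¹, Ea = 8.00 kJ mol⁻¹)
    substrate + initiating radical → capped initiator + first chain carrier (k = 2.97 × 10⁵ M⁻¹ s⁻¹, Ea = 27.0 kJ mol⁻¹)
    (constants at 50 °C)

At 20.0 h, winter's own crossover time is 23.5 h against the 22.9 h carried from grey, but that closeness proves little, as the carried value rests on one scattered grey reading at another temperature. The gap between the flasks is due to the difference in c(partner): dawn's 79.4% becomes 54.0% without it. Part of dawn's share is the pairing to idle adduct: at 20.0 h that form stands at 13.2% of the substrate charged, within dawn's target of 15.5%, and without the pairing dawn gives 27.8%. Now stop winter at 5.0 h: the crossover time 22.9 h gives 82.1%, and that flask gives 85.1%.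

The earlier runs and the new flask were computed for an exercise.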